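**Plan**

1. Retrosynthesis cuts the ester C–O bond, then C11–C12 (side chain), then takes the ring-B groups (C8 methyl, C7=C8, C11) back to a C9 ketone, and last opens ring A at C2–C3 and C4–C5. This excises an isobutyryl unit (C3–C4) from a ring-B cyclohexanone that carries a 2-sulfonylethyl arm (C1–C2) on C10.
2. Forward: ring B comes from 2-methylcyclohexane-1,3-dione; ring A is annulated onto it in one pot; ring B is then elaborated (C8 methyl, C7=C8, C9=C11); the C12–C16 chain is joined by hydroboration and copper allyl–alkyl coupling; the ester is made last.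
3. Enabling feature: in ring B the C5 carbonyl and the C9 oxygen are 1,3 across quaternary C10. An α-bromoisobutyrate on O-9 therefore reaches C5 through a six-membered lactone, and its carbonyl carbon (C3) then lies within reach of the sulfonyl-activated C2 of the arm.
4. Stereochemistry: C10 by enzymatic desymmetrisation; 5-H by acetate-directed hydrogenation anti to the C10 methyl; the axial 3-OH by a bulky hydride; 9-H by hydroboration anti to the C10 methyl; 13E by anti-SN2′ coupling; the acyl stereocentre from (S)-3-methylpentanoic acid.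
5. Ring atoms carry labdane numbers in all names below (ring A: C1–C5 and C10; ring B: C5–C10; chain C11–C16).

Key step: step 4

Assumption: the yeast reduction in step 2 is taken to follow the course known for 2-alkyl-2-methylcyclohexane-1,3-diones (one enantiotopic carbonyl reduced, hydroxyl cis to the larger arm); only the configuration of the quaternary carbon is carried into the target.

**Route**

Step 1
Reactants: 1 2-methylcyclohexane-1,3-dione; 2 phenyl vinyl sulfone
Product: 3 2-methyl-2-[2-(phenylsulfonyl)ethyl]cyclohexane-1,3-dione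
Conditions: Et3N, MeCN, 60 °C
Reagents that add atoms: none
Why: Michael addition of the doubly activated carbon of the dione to the vinyl sulfone should form the quaternary carbon (future C10) and install the C1–C2 arm with a sulfonyl group that later makes C2 a carbanion.

Step 2
Reactants: 3 2-methyl-2-[2-(phenylsulfonyl)ethyl]cyclohexane-1,3-dione
Product: 4 (2S,3S)-3-hydroxy-2-methyl-2-[2-(phenylsulfonyl)ethyl]cyclohexan-1-one
Conditions: baker's yeast, sucrose, H2O (1% DMSO), 30 °C
Reagents that add atoms: none
Why: Enantiotopic-group-selective bioreduction of the prochiral 2,2-disubstituted 1,3-dione should reduce one carbonyl only, which fixes the quaternary carbon (future C10) and gives the carbinol (future C9) with hydroxyl cis to the larger arm.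

Step 3
Reactants: 4 (2S,3S)-3-hydroxy-2-methyl-2-[2-(phenylsulfonyl)ethyl]cyclohexan-1-one; 5 2-bromo-2-methylpropanoyl bromide
Product: 6 (1S,2S)-2-methyl-3-oxo-2-[2-(phenylsulfonyl)ethyl]cyclohexyl 2-bromo-2-methylpropanoate
Conditions: pyridine, DMAP (cat.), CH2Cl2, 0 °C to rt
Reagents that add atoms: none
Why: DMAP-catalysed acylation of the hindered secondary alcohol by the acyl bromide should attach the future C3–C4 unit to O-9 without touching a stereocentre.

Step 4
Reactants: 6 (1S,2S)-2-methyl-3-oxo-2-[2-(phenylsulfonyl)ethyl]cyclohexyl 2-bromo-2-methylpropanoate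
Product: 9 β-keto sulfone diol (cis-fused 5,9-dihydroxy-4,4,10-trimethyl-2-(phenylsulfonyl)decalin-3-one; 5-OH cis to the C10 methyl; 9-OH trans to it; C2 epimers), via samarium ester enolate 7 (not isolated), via bridged lactone samarium alkoxide 8 (not isolated)
Conditions: SmI2 (2.2 equiv), THF, −78 °C; then LDA (3.5 equiv), −78 to 0 °C; aq NH4Cl
Reagents that add atoms: none
Why: SmI2 should reduce the tertiary C–Br bond of 6 faster than the ketone to give the trivalent samarium enolate 7, whose C4 adds to the C5 carbonyl in an intramolecular Reformatsky reaction (6-(enolexo)-exo-trig aldol) that closes the bridged δ-lactone 8 and forms C4–C5; LDA, added only after the ketone is consumed, then removes a proton α to the sulfone (the lactone has no α-hydrogen), and the C2 carbanion attacks the lactone carbonyl C3 (6-exo-trig nucleophilic acyl substitution of Claisen/Dieckmann type), which closes ring A, forms C2–C3 and releases O-9. The closest known reaction types are the samarium diiodide Reformatsky cyclisation of β-(bromoacyloxy) ketones to β-hydroxy δ-lactones and the acylation of lithiated sulfones by lactones. The new C5 stereocentre is set by the tether, because C4 is delivered to the carbonyl face syn to O-9 (cis ring fusion); it is erased in step 7, and the C2 epimers do not matter because the sulfonyl group leaves in step 5. The selectivity needed is one of order: the C4 enolate must exist before any base is present, so that neither ketone enolisation nor direct O-to-C acyl transfer to C2 can compete, and reductive enolate formation from the bromide secures this. The β-keto sulfone is deprotonated as it forms, which drives the acyl substitution and keeps C3 from accepting a retro-aldol cleavage of the C5 alkoxide.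

Step 5
Reactants: 9 β-keto sulfone diol
Product: 10 keto diol (cis-fused 5,9-dihydroxy-4,4,10-trimethyldecalin-3-one; 5-OH cis to the C10 methyl; 9-OH trans to it)
Conditions: aluminium amalgam (Al/Hg), THF–H2O, 0 °C to rt
Reagents that add atoms: none
Why: Reductive desulfonylation of a β-keto sulfone by aluminium amalgam should remove the activating group, leave C2 as CH2 and delete the C2 stereocentre.

Step 6
Reactants: 10 keto diol
Product: 11 9-acetoxy-5-hydroxy-4,4,10-trimethyl-cis-decalin-3-one
Conditions: Ac2O, pyridine, DMAP (cat.), CH2Cl2, 0 °C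
Reagents that add atoms: acetic anhydride CC(=O)OC(C)=O
Why: Selective acetylation of the secondary C9 hydroxyl (the tertiary C5 hydroxyl should not react) protects O-9 for the dehydration and supplies a directing group for step 8.

Step 7
Reactants: 11 9-acetoxy-5-hydroxy-4,4,10-trimethyl-cis-decalin-3-one
Product: 12 9-acetoxy-4,4,10-trimethyl-Δ5-octalin-3-one (C5=C6; acetoxy trans to the C10 methyl)
Conditions: Burgess reagent, toluene, 70 °C
Reagents that add atoms: none
Why: Burgess dehydration (syn elimination) of the tertiary alcohol can only take a hydrogen from C6 because C4 and C10 are quaternary, so the C5=C6 alkene should form regiospecifically and the cis ring fusion is erased.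

Step 8
Reactants: 12 9-acetoxy-4,4,10-trimethyl-Δ5-octalin-3-one
Product: 13 9-acetoxy-4,4,10-trimethyl-trans-decalin-3-one (5-H and 9-OAc both trans to the C10 methyl)
Conditions: H2 (1 atm), [Ir(cod)(PCy3)(py)]PF6 (10 mol %), CH2Cl2, rt
Reagents that add atoms: none
Why: Ester-directed homogeneous hydrogenation (Crabtree catalyst) should deliver hydrogen to the alkene face that carries the C9 acetoxy group, which is also the face anti to the angular C10 methyl, so 5-H is set trans to that methyl (trans-decalin).

Step 9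
Reactants: 13 9-acetoxy-4,4,10-trimethyl-trans-decalin-3-one
Product: 14 9-acetoxy-4,4,10-trimethyl-trans-decalin-3-ol (3-OH axial; trans to the C10 methyl)
Conditions: LiB(s-Bu)3H (L-Selectride), THF, −78 °C
Reagents that add atoms: none
Why: The bulky hydride should attack the 4,4-dimethyl-3-ketone from the equatorial direction and give the axial (3S) alcohol, as is usual for such ketones, while the hindered acetate survives at low temperature.

Step 10
Reactants: 14 9-acetoxy-4,4,10-trimethyl-trans-decalin-3-ol
Product: 15 9-acetoxy-3-(tert-butyldimethylsilyloxy)-4,4,10-trimethyl-trans-decalin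
Conditions: TBSOTf, 2,6-lutidine, CH2Cl2, 0 °C
Reagents that add atoms: tert-butyldimethylsilyl trifluoromethanesulfonate CC(C)(C)[Si](C)(C)OS(=O)(=O)C(F)(F)F
Why: Silylation with the silyl triflate should mask the hindered axial alcohol for the oxidation, enolate and ylide steps that follow.

Step 11
Reactants: 15 9-acetoxy-3-(tert-butyldimethylsilyloxy)-4,4,10-trimethyl-trans-decalin
Product: 16 3-(tert-butyldimethylsilyloxy)-4,4,10-trimethyl-trans-decalin-9-ol
Conditions: K2CO3, MeOH, 40 °C
Reagents that add atoms: none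
Why: Base-catalysed transesterification with methanol should remove the acetate and leave the silyl ether untouched.

Step 12
Reactants: 16 3-(tert-butyldimethylsilyloxy)-4,4,10-trimethyl-trans-decalin-9-ol
Product: 17 3-(tert-butyldimethylsilyloxy)-4,4,10-trimethyl-trans-decalin-9-one
Conditions: Dess–Martin periodinane, NaHCO3, CH2Cl2, rt
Reagents that add atoms: none
Why: Dess–Martin oxidation should return C9 to the ketone level, which removes the temporary C9 stereocentre as planned.

Step 13
Reactants: 17 3-(tert-butyldimethylsilyloxy)-4,4,10-trimethyl-trans-decalin-9-one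
Product: 19 3-(tert-butyldimethylsilyloxy)-4,4,8,10-tetramethyl-trans-decalin-9-one (C8 epimers), via lithium enolate 18 (not isolated)
Conditions: LDA, THF, −78 °C; MeI, DMPU, −78 to 0 °C
Reagents that add atoms: iodomethane CI
Why: Enolate alkylation should be regiospecific because C8 is the only enolisable position (C10 is quaternary), and the C8 configuration is irrelevant since C8 becomes sp2 in step 14.

Step 14
Reactants: 19 3-(tert-butyldimethylsilyloxy)-4,4,8,10-tetramethyl-trans-decalin-9-one
Product: 21 3-(tert-butyldimethylsilyloxy)-4,4,8,10-tetramethyl-trans-Δ7-octalin-9-one (C7=C8 enone), via trimethylsilyl enol ether 20 (not isolated)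
Conditions: LDA, Me3SiCl, THF, −78 °C; then Pd(OAc)2, MeCN, rt
Reagents that add atoms: none
Why: Saegusa–Ito oxidation of the only possible silyl enol ether should give the 8-methyl enone by β-hydride elimination from C7.

Step 15
Reactants: 21 3-(tert-butyldimethylsilyloxy)-4,4,8,10-tetramethyl-trans-Δ7-octalin-9-one
Product: 22 3-(tert-butyldimethylsilyloxy)-4,4,8,10-tetramethyl-9-methylene-trans-Δ7-octalin (C7=C8 and C9=C11 diene)
Conditions: Ph3PCH3Br, KOt-Bu, toluene, 90 °C
Reagents that add atoms: methyltriphenylphosphonium bromide C[P+](c1ccccc1)(c1ccccc1)c1ccccc1.[Br-]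
Why: Wittig methylenation with the salt-free ylide in hot toluene is established for hindered ketones and should convert the C9 carbonyl into the exocyclic C9=C11 alkene.

Step 16
Reactants: 23 (tert-butyldimethylsilyloxy)acetaldehyde; 24 isopropenylmagnesium bromide
Product: 25 1-(tert-butyldimethylsilyloxy)-3-methylbut-3-en-2-ol (racemic)
Conditions: THF, −78 °C; aq NH4Cl
Reagents that add atoms: none
Why: Grignard 1,2-addition to the aldehyde should give the secondary allylic alcohol, whose stereocentre is lost in step 18.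

Step 17
Reactants: 25 1-(tert-butyldimethylsilyloxy)-3-methylbut-3-en-2-ol
Product: 26 1-(tert-butyldimethylsilyloxy)-3-methylbut-3-en-2-yl diethyl phosphate
Conditions: ClP(O)(OEt)2, pyridine, DMAP (cat.), CH2Cl2, 0 °C
Reagents that add atoms: diethyl chlorophosphate CCOP(=O)(Cl)OCC
Why: Phosphorylation of the allylic alcohol installs the leaving group for the copper-mediated anti-SN2′ coupling.

Step 18
Reactants: 22 3-(tert-butyldimethylsilyloxy)-4,4,8,10-tetramethyl-9-methylene-trans-Δ7-octalin; 26 1-(tert-butyldimethylsilyloxy)-3-methylbut-3-en-2-yl diethyl phosphate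
Product: 28 (3S,5S,9R,10S,13E)-3,15-bis(tert-butyldimethylsilyloxy)labda-7,13-diene, via B-alkyl-9-BBN 27 (not isolated)
Conditions: 9-BBN, THF, 0 to 50 °C; then 26, CuOAc (10 mol %), KOt-Bu, THF, 50 °C
Reagents that add atoms: none
Why: Hydroboration with 9-BBN should put boron on terminal C11 and hydrogen on C9 from the face anti to the axial C10 methyl (9R, C11 equatorial), and the copper-catalysed γ-selective allyl–alkyl coupling (anti-SN2′) should then join C11 to C12 and form the 13E alkene, because the CH2OSi group avoids the incoming chain.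

Step 19
Reactants: 28 (3S,5S,9R,10S,13E)-3,15-bis(tert-butyldimethylsilyloxy)labda-7,13-diene
Product: 29 (3S,5S,9R,10S,13E)-labda-7,13-diene-3,15-diol
Conditions: TBAF, THF, 50 °C
Reagents that add atoms: none
Why: Fluoride-mediated desilylation should cleave both silyl ethers without affecting the two alkenes.

Step 20
Reactants: 29 (3S,5S,9R,10S,13E)-labda-7,13-diene-3,15-diol; 30 (S)-3-methylpentanoic acid
Product: 31 (3S,5S,9R,10S,13E)-3-hydroxylabda-7,13-dien-15-yl (S)-3-methylpentanoate
Conditions: EDC·HCl, DMAP (cat.), CH2Cl2, 0 °C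
Reagents that add atoms: none
Why: Carbodiimide (Steglich-type) esterification should acylate only the primary allylic hydroxyl, since the axial C3 hydroxyl next to the gem-dimethyl carbon is far less reactive, and the acid stereocentre is not α to the carbonyl and cannot epimerise.

**Compound list**

1 | 2-methylcyclohexane-1,3-dione | CC1C(=O)CCCC1=O | starting material
2 | phenyl vinyl sulfone | C=CS(=O)(=O)c1ccccc1 | starting material
3 | 2-methyl-2-[2-(phenylsulfonyl)ethyl]cyclohexane-1,3-dione | CC1(CCS(=O)(=O)c2ccccc2)C(=O)CCCC1=O | intermediate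
4 | (2S,3S)-3-hydroxy-2-methyl-2-[2-(phenylsulfonyl)ethyl]cyclohexan-1-one | O[C@H]1CCCC(=O)[C@@]1(C)CCS(=O)(=O)c1ccccc1 | intermediate
5 | 2-bromo-2-methylpropanoyl bromide | CC(C)(Br)C(=O)Br | starting material
6 | (1S,2S)-2-methyl-3-oxo-2-[2-(phenylsulfonyl)ethyl]cyclohexyl 2-bromo-2-methylpropanoate | CC(C)(Br)C(=O)O[C@H]1CCCC(=O)[C@@]1(C)CCS(=O)(=O)c1ccccc1 | intermediate
7 | samarium ester enolate of 6 (bromine lost; O-samarium diiodide enolate) | CC(C)=C(O[Sm](I)I)O[C@H]1CCCC(=O)[C@@]1(C)CCS(=O)(=O)c1ccccc1 | intermediate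
8 | bridged lactone samarium alkoxide: (1S,5S,9S)-5-hydroxy-4,4,9-trimethyl-9-[2-(phenylsulfonyl)ethyl]-2-oxabicyclo[3.3.1]nonan-3-one as its O-samarium diiodide alkoxide | O=C1O[C@H]2CCC[C@@](O[Sm](I)I)(C1(C)C)[C@@]2(C)CCS(=O)(=O)c1ccccc1 | intermediate
9 | cis-fused 5,9-dihydroxy-4,4,10-trimethyl-2-(phenylsulfonyl)decalin-3-one (5-OH cis, 9-OH trans to the C10 methyl; C2 epimers) | O[C@H]1CCC[C@@]2(O)C(C)(C)C(=O)C(S(=O)(=O)c3ccccc3)C[C@@]12C | intermediate
10 | cis-fused 5,9-dihydroxy-4,4,10-trimethyldecalin-3-one (5-OH cis, 9-OH trans to the C10 methyl) | O[C@H]1CCC[C@@]2(O)C(C)(C)C(=O)CC[C@@]12C | intermediate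
11 | 9-acetoxy-5-hydroxy-4,4,10-trimethyl-cis-decalin-3-one | CC(=O)O[C@H]1CCC[C@@]2(O)C(C)(C)C(=O)CC[C@@]12C | intermediate
12 | 9-acetoxy-4,4,10-trimethyl-Δ5-octalin-3-one | CC(=O)O[C@H]1CCC=C2C(C)(C)C(=O)CC[C@@]12C | intermediate
13 | 9-acetoxy-4,4,10-trimethyl-trans-decalin-3-one (5-H and 9-OAc trans to the C10 methyl) | CC(=O)O[C@H]1CCC[C@@H]2C(C)(C)C(=O)CC[C@@]12C | intermediate
14 | 9-acetoxy-4,4,10-trimethyl-trans-decalin-3-ol (3-OH axial, trans to the C10 methyl) | CC(=O)O[C@H]1CCC[C@@H]2C(C)(C)[C@@H](O)CC[C@@]12C | intermediate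
15 | 9-acetoxy-3-(tert-butyldimethylsilyloxy)-4,4,10-trimethyl-trans-decalin | CC(=O)O[C@H]1CCC[C@@H]2C(C)(C)[C@@H](O[Si](C)(C)C(C)(C)C)CC[C@@]12C | intermediate
16 | 3-(tert-butyldimethylsilyloxy)-4,4,10-trimethyl-trans-decalin-9-ol | O[C@H]1CCC[C@@H]2C(C)(C)[C@@H](O[Si](C)(C)C(C)(C)C)CC[C@@]12C | intermediate
17 | 3-(tert-butyldimethylsilyloxy)-4,4,10-trimethyl-trans-decalin-9-one | O=C1CCC[C@@H]2C(C)(C)[C@@H](O[Si](C)(C)C(C)(C)C)CC[C@@]12C | intermediate
18 | lithium enolate of 17 (C8=C9) | [Li]OC1=CCC[C@@H]2C(C)(C)[C@@H](O[Si](C)(C)C(C)(C)C)CC[C@@]12C | intermediate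
19 | 3-(tert-butyldimethylsilyloxy)-4,4,8,10-tetramethyl-trans-decalin-9-one (C8 epimers) | O=C1C(C)CC[C@@H]2C(C)(C)[C@@H](O[Si](C)(C)C(C)(C)C)CC[C@@]12C | intermediate
20 | trimethylsilyl enol ether of 19 (C8=C9) | C[Si](C)(C)OC1=C(C)CC[C@@H]2C(C)(C)[C@@H](O[Si](C)(C)C(C)(C)C)CC[C@@]12C | intermediate
21 | 3-(tert-butyldimethylsilyloxy)-4,4,8,10-tetramethyl-trans-Δ7-octalin-9-one | O=C1C(C)=CC[C@@H]2C(C)(C)[C@@H](O[Si](C)(C)C(C)(C)C)CC[C@@]12C | intermediate
22 | 3-(tert-butyldimethylsilyloxy)-4,4,8,10-tetramethyl-9-methylene-trans-Δ7-octalin | C=C1C(C)=CC[C@@H]2C(C)(C)[C@@H](O[Si](C)(C)C(C)(C)C)CC[C@@]12C | intermediate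
23 | (tert-butyldimethylsilyloxy)acetaldehyde | CC(C)(C)[Si](C)(C)OCC=O | starting material
24 | isopropenylmagnesium bromide | CC(=C)[Mg]Br | starting material
25 | 1-(tert-butyldimethylsilyloxy)-3-methylbut-3-en-2-ol (racemic) | CC(=C)C(O)CO[Si](C)(C)C(C)(C)C | intermediate
26 | 1-(tert-butyldimethylsilyloxy)-3-methylbut-3-en-2-yl diethyl phosphate (racemic) | CCOP(=O)(OCC)OC(CO[Si](C)(C)C(C)(C)C)C(C)=C | intermediate
27 | B-alkyl-9-BBN (boron on C11; 9-H trans to the C10 methyl) | B1(C2CCCC1CCC2)C[C@@H]1C(C)=CC[C@@H]2C(C)(C)[C@@H](O[Si](C)(C)C(C)(C)C)CC[C@@]12C | intermediate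
28 | (3S,5S,9R,10S,13E)-3,15-bis(tert-butyldimethylsilyloxy)labda-7,13-diene | CC(C)(C)[Si](C)(C)OC/C=C(\C)CC[C@@H]1C(C)=CC[C@@H]2C(C)(C)[C@@H](O[Si](C)(C)C(C)(C)C)CC[C@@]12C | intermediate
29 | (3S,5S,9R,10S,13E)-labda-7,13-diene-3,15-diol | OC/C=C(\C)CC[C@@H]1C(C)=CC[C@@H]2C(C)(C)[C@@H](O)CC[C@@]12C | intermediate
30 | (S)-3-methylpentanoic acid | CC[C@H](C)CC(=O)O | starting material
31 | (3S,5S,9R,10S,13E)-3-hydroxylabda-7,13-dien-15-yl (S)-3-methylpentanoate | CC[C@H](C)CC(=O)OC/C=C(\C)CC[C@@H]1C(C)=CC[C@@H]2C(C)(C)[C@@H](O)CC[C@@]12C | target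

**Step count and risks**

Total steps: 20. Longest linear sequence: 18 (steps 1–15 and 18–20).

The three steps most likely to fail:

1. Step 4. The samarium aldolate may undergo retro-aldol opening once base is added, or the hindered lactone carbonyl may resist attack by the sulfonyl carbanion, so that ring A does not close. The fallback sets out from 4 and returns at 10, and forms the two bonds in the reverse order. Acylation of 4 with 2-methylpropanoyl chloride (pyridine, DMAP) gives the isobutyrate ester F1. LDA (2.5 equiv, THF, −78 °C) then makes the sulfonyl carbanion, which takes the acyl group from O-9 through a six-membered transition state to give the β-keto sulfone F2 (C2–C3 bond). Aluminium amalgam removes the sulfonyl group to give the hydroxy diketone F3. KOt-Bu in t-BuOH/THF closes C4–C5 by intramolecular aldol addition of the isopropyl ketone to the ring carbonyl, which should give the cis-fused ketol 10.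

2. Step 18. Boron-to-copper transfer from the hindered alkylborane may be slow, and the coupling may lose γ-selectivity or E geometry. The fallback sets out from 22 (through borane 27) and returns at 29, and builds the alkene by a stereodefined carbometalation. Oxidation of 27 with NaOH/H2O2 gives the primary alcohol F4, and I2/PPh3/imidazole gives the iodide F5. Displacement with lithiated 1-(trimethylsilyl)propyne (n-BuLi, THF/DMPU) gives the silyl alkyne F6, and K2CO3/MeOH gives the terminal alkyne F7. Zirconium-catalysed methylalumination (Me3Al, Cp2ZrCl2) followed by n-BuLi and paraformaldehyde gives the (E)-allylic alcohol F8 by syn addition. TBAF then gives diol 29.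

3. Step 2. The yeast reductases may convert the polar sulfone substrate slowly or discriminate poorly between the two enantiotopic carbonyls. The fallback sets out from 3 and returns at 4 by kinetic resolution. NaBH4 (substoichiometric, MeOH, −20 °C) reduces one carbonyl anti to the larger arm to give the racemic hydroxy ketone F9. Lipase-catalysed acylation (Burkholderia cepacia lipase, vinyl acetate) should acetylate the (3R)-alcohol to the acetate F10 and leave (2S,3S)-4, which is separated.

**Further compounds**

F1 | step 4 | (1S,2S)-2-methyl-3-oxo-2-[2-(phenylsulfonyl)ethyl]cyclohexyl 2-methylpropanoate | CC(C)C(=O)O[C@H]1CCCC(=O)[C@@]1(C)CCS(=O)(=O)c1ccccc1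
F2 | step 4 | (2S,3S)-3-hydroxy-2-methyl-2-[4-methyl-3-oxo-2-(phenylsulfonyl)pentyl]cyclohexan-1-one (side-chain epimers) | O[C@H]1CCCC(=O)[C@@]1(C)CC(C(=O)C(C)C)S(=O)(=O)c1ccccc1
F3 | step 4 | (2S,3S)-3-hydroxy-2-methyl-2-(4-methyl-3-oxopentyl)cyclohexan-1-one | O[C@H]1CCCC(=O)[C@@]1(C)CCC(=O)C(C)C
F4 | step 18 | 11-hydroxy compound (3-silyloxy drim-7-en-11-ol type; 9-H trans to the C10 methyl) | OC[C@@H]1C(C)=CC[C@@H]2C(C)(C)[C@@H](O[Si](C)(C)C(C)(C)C)CC[C@@]12C
F5 | step 18 | 11-iodide of F4 | IC[C@@H]1C(C)=CC[C@@H]2C(C)(C)[C@@H](O[Si](C)(C)C(C)(C)C)CC[C@@]12C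
F6 | step 18 | 14-(trimethylsilyl)-13-alkyne (C11–C12–C13≡C14–SiMe3) | C[Si](C)(C)C#CCC[C@@H]1C(C)=CC[C@@H]2C(C)(C)[C@@H](O[Si](C)(C)C(C)(C)C)CC[C@@]12C
F7 | step 18 | terminal 13-alkyne | C#CCC[C@@H]1C(C)=CC[C@@H]2C(C)(C)[C@@H](O[Si](C)(C)C(C)(C)C)CC[C@@]12C
F8 | step 18 | (13E)-3-(tert-butyldimethylsilyloxy)labda-7,13-dien-15-ol | OC/C=C(\C)CC[C@@H]1C(C)=CC[C@@H]2C(C)(C)[C@@H](O[Si](C)(C)C(C)(C)C)CC[C@@]12C
F9 | step 2 | rac-(2S*,3S*)-3-hydroxy-2-methyl-2-[2-(phenylsulfonyl)ethyl]cyclohexan-1-one | OC1CCCC(=O)C1(C)CCS(=O)(=O)c1ccccc1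
F10 | step 2 | (1R,2R)-2-methyl-3-oxo-2-[2-(phenylsulfonyl)ethyl]cyclohexyl acetate | CC(=O)O[C@@H]1CCCC(=O)[C@]1(C)CCS(=O)(=O)c1ccccc1
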